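**Plan**

- Numbering: C1 ketone, C2=C3(Me), cyclobutane C4–C5–C11–C10, C6 gem-dimethyl, C7 (O-angelate), C8, C9 (O-isovalerate), C10 (methyl). The retrosynthesis cuts the two ester C–O bonds and the C7–H/C9–H bonds (back to a 7,9-diketone), then C2=C3 (aldol condensation), then the C4–H/C11–H pair (back to a C4–C11 bicyclobutane bond). Further back it cuts the C11–acetyl bond, C4–C5/C4–C11 (carbenoid addition), C5=C11 (metathesis), C8–C9 (Claisen acylation) and C10–C4 (enolate alkylation).
- Forward, the chain is joined C10–C4, then C8–C9. The rings arise in the order seven-membered ring, bicyclobutane, cyclobutane (bicyclo[4.1.1]octane), cyclohexenone (bicyclo[3.1.1]heptenone).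
- Enabling feature: C4 and C11 are each bonded to both C5 and C10. With C7 and C9 as ketals, the 4,11-diacetylbicyclo[4.1.1]octane therefore has a mirror plane through C5, C10 and the C6–C9 bridge. Its two acetyls are enantiotopic, and the core becomes chiral only when one of them is chosen as the C1 ketone.
- Stereochemistry: every compound before the key step is racemic or achiral. A chiral primary amine fixes C4, C5, C10 and C11 in one closure. C9 comes from a CBS reduction and C7 from a 1,3-anti hydride delivery (Evans–Tishchenko), which also places the isovalerate.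

Key step: step 11

Assumption: one pseudo-enantiomer of the cinchona primary amine is taken to select the acetyl that leads to the enantiomer drawn (a calibration run settles which); racemic intermediates are written without tags or as one enantiomer.

**Step 1**
Reactants: 1 2-methylbut-3-enoic acid; 2 methyl bromoacetate
Product: 3 rac-2-ethenyl-4-methoxy-2-methyl-4-oxobutanoic acid
Conditions: LiN(i-Pr)2 (2.2 equiv), THF, −78 to 0 °C; then 2, −78 °C to rt; aq. HCl
Reagents that add atoms: none
Why: α-selective alkylation of the lithium dienediolate (dianion) of a β,γ-unsaturated acid by a reactive α-bromo ester builds the quaternary C10 (racemic) carrying the vinyl group (future C11) and the acetate arm (future C4).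

**Step 2**
Reactants: 4 2,2-dimethylbut-3-enoic acid
Product: 5 3,3-dimethylpent-4-en-2-one
Conditions: MeLi (2.2 equiv), Et2O, 0 °C to rt; then H2O
Reagents that add atoms: methyllithium, [Li]C
Why: addition of methyllithium to the lithium carboxylate stops at the gem-diolate, which gives the methyl ketone only on hydrolysis (carboxylic acid to methyl ketone).

**Step 3**
Reactants: 3 rac-2-ethenyl-4-methoxy-2-methyl-4-oxobutanoic acid; 5 3,3-dimethylpent-4-en-2-one
Product: 7 rac-methyl 3-ethenyl-3,7,7-trimethyl-4,6-dioxonon-8-enoate, via acid chloride 6 (not isolated)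
Conditions: 3, (COCl)2, DMF (cat.), CH2Cl2, 0 °C to rt, evaporate; then 5, MgBr2·OEt2 (2.5 equiv), i-Pr2NEt (3 equiv), CH2Cl2, rt
Reagents that add atoms: oxalyl chloride, O=C(Cl)C(Cl)=O (supplies the chlorine of 6 only; no atoms in 7)
Why: Claisen-type C-acylation under soft enolisation (magnesium enolate, amine base) of a ketone with a single enolisable position forms C8–C9 without a strong base touching the ester arm.

**Step 4**
Reactants: 7 rac-methyl 3-ethenyl-3,7,7-trimethyl-4,6-dioxonon-8-enoate
Product: 8 rac-methyl 2-(1,4,4-trimethyl-5,7-dioxocyclohept-2-en-1-yl)acetate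
Conditions: second-generation Hoveyda–Grubbs catalyst RuCl2(H2IMes)(=CH-C6H4-2-O-i-Pr) (5 mol%), toluene (5 mM), 80 °C
Reagents that add atoms: none
Why: ring-closing metathesis of the two terminal vinyl groups closes the seven-membered ring with the cis C5=C11 alkene through the diketo tautomer, driven by loss of ethylene.

**Step 5**
Reactants: 8 rac-methyl 2-(1,4,4-trimethyl-5,7-dioxocyclohept-2-en-1-yl)acetate
Product: 9 rac-methyl 2-[5,5:7,7-bis(ethylenedioxy)-1,4,4-trimethylcyclohept-2-en-1-yl]acetate
Conditions: Me3SiOCH2CH2OSiMe3 (4 equiv), TMSOTf (10 mol%), CH2Cl2, −78 to 0 °C; pyridine quench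
Reagents that add atoms: 1,2-bis(trimethylsilyloxy)ethane, C[Si](C)(C)OCCO[Si](C)(C)C
Why: Noyori ketalisation is aprotic and cold, which avoids the enol-ether and retro-Claisen pathways of β-diketones and masks both carbonyls (C7, C9) next to quaternary carbons.

**Step 6**
Reactants: 9 rac-methyl 2-[5,5:7,7-bis(ethylenedioxy)-1,4,4-trimethylcyclohept-2-en-1-yl]acetate
Product: 11 rac-methyl 2-diazo-2-[5,5:7,7-bis(ethylenedioxy)-1,4,4-trimethylcyclohept-2-en-1-yl]acetate, via trifluoroacetyl ester 10 (not isolated)
Conditions: LiN(SiMe3)2, THF, −78 °C; CF3CO2CH2CF3; then MsN3, Et3N, H2O (1 equiv), MeCN, rt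
Reagents that add atoms: methanesulfonyl azide, CS(=O)(=O)N=[N+]=[N-]; 2,2,2-trifluoroethyl trifluoroacetate, O=C(OCC(F)(F)F)C(F)(F)F (trifluoroacetyl group of 10 only)
Why: deacylative (detrifluoroacetylative) Regitz diazo transfer acts at the only enolisable C–H left, the ester CH2 (future C4).

**Step 7**
Reactants: 11 rac-methyl 2-diazo-2-[5,5:7,7-bis(ethylenedioxy)-1,4,4-trimethylcyclohept-2-en-1-yl]acetate
Product: 12 rac-methyl 3,3:5,5-bis(ethylenedioxy)-2,6,6-trimethyltricyclo[5.1.0.0(2,8)]octane-1-carboxylate
Conditions: Rh2(cap)4 (dirhodium tetrakis(caprolactamate), 1 mol%), CH2Cl2, 40 °C, slow addition of 11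
Reagents that add atoms: none
Why: intramolecular cyclopropanation of an α-allyl α-diazo ester (bicyclobutanation) by a carbenoid that has no β-hydrogen (C10 is quaternary) forms C4–C5 and C4–C11; the cis ring alkene forces the C6–C9 chain across the endo positions of the wing carbons, so C4, C5 and C11 follow from C10 as one racemic diastereomer, and the weakly electrophilic carboxamidate catalyst disfavours C–H insertion into the dioxolanes.

**Step 8**
Reactants: 12 rac-methyl 3,3:5,5-bis(ethylenedioxy)-2,6,6-trimethyltricyclo[5.1.0.0(2,8)]octane-1-carboxylate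
Product: 13 rac-3,3:5,5-bis(ethylenedioxy)-1-(1-methoxyethenyl)-2,6,6-trimethyltricyclo[5.1.0.0(2,8)]octane
Conditions: Cp2TiMe2 (2.5 equiv), toluene/THF, 70 °C, dark
Reagents that add atoms: dimethyltitanocene, [CH3-].[CH3-].[Ti+4].[cH-]1cccc1.[cH-]1cccc1
Why: Petasis methylenation turns the ester into a methyl enol ether, a masked acetyl that tolerates the organolithium of the next step.

**Step 9**
Reactants: 13 rac-3,3:5,5-bis(ethylenedioxy)-1-(1-methoxyethenyl)-2,6,6-trimethyltricyclo[5.1.0.0(2,8)]octane
Product: 15 1,8-diacetyl-3,3:5,5-bis(ethylenedioxy)-2,6,6-trimethyltricyclo[5.1.0.0(2,8)]octane, via acetyl enol ether 14 (not isolated)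
Conditions: s-BuLi, TMEDA, Et2O, −78 to −20 °C; MeC(O)N(OMe)Me, −78 °C to rt; then aq. oxalic acid, THF, 0 °C
Reagents that add atoms: N-methoxy-N-methylacetamide, CC(=O)N(C)OC; water, O
Why: bridgehead lithiation of the bicyclobutane (acidic, high s-character C–H on the open convex face, whereas the rear of the central bond is screened by the quaternary C6 and C9), Weinreb acylation and mild enol-ether hydrolysis give the mirror-symmetric 1,3-diacetylbicyclobutane.

**Step 10**
Reactants: 15 1,8-diacetyl-3,3:5,5-bis(ethylenedioxy)-2,6,6-trimethyltricyclo[5.1.0.0(2,8)]octane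
Product: 16 meso-7,8-diacetyl-2,2:4,4-bis(ethylenedioxy)-1,5,5-trimethylbicyclo[4.1.1]octane (both acetyls anti to the C2–C5 bridge; the 4,11-diacetyl compound in the numbering of the plan)
Conditions: SmI2 (2.5 equiv), THF, MeOH, −78 °C; then AcOH (cat.), toluene, 50 °C
Reagents that add atoms: none
Why: single-electron reductive cleavage of the strained central bond flanked by two ketones (as in SmI2 opening of cyclopropyl ketones) gives a bis-enolate, and protonation with acid equilibration of the enolisable C4 and C11 should place both acetyls anti to the C6–C9 bridge, because the syn positions are eclipsed with the quaternary C6 and C9.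

**Step 11**
Reactants: 16 meso-7,8-diacetyl-2,2:4,4-bis(ethylenedioxy)-1,5,5-trimethylbicyclo[4.1.1]octane
Product: 18 (4R,5S,10R,11R)-longipin-2-en-1-one 7,9-bis(ethylene ketal), via ketol 17 (not isolated)
Conditions: 9-amino-9-deoxy-epi-quinine or 9-amino-9-deoxy-epi-quinidine (20 mol%, whichever gives 18), AcOH (60 mol%), toluene, 40 °C
Reagents that add atoms: none
Why: Proposed new method: the primary amine condenses with one acetyl of 16 to an enamine (C1–C2) that adds to the other, acid-activated acetyl carbonyl (C3), and E1cB loss of water from ketol 17 gives the conjugated enone irreversibly; the closest known reaction type is the primary-amine/acid-catalysed desymmetrising aldol condensation of acyclic 4-substituted heptane-2,6-diones to 5-substituted 3-methylcyclohex-2-enones, extended here to a diketone whose 3- and 5-positions are tied into a cyclobutane. The ring closed is the six-membered C1–C2–C3–C4–C10–C11 ring (equally C1–C2–C3–C4–C5–C11) in a 6-enolexo-exo-trig mode, which lays the three-carbon bridge of a bicyclo[3.1.1]heptenone across the cyclobutane face opposite the C6–C9 bridge. C4, C5, C10 and C11 already have the right relative configuration; the step creates their absolute sense, which depends only on which enantiotopic acetyl becomes the nucleophile, a choice controlled by the cinchona scaffold whose protonated quinuclidine binds the electrophilic carbonyl. The selectivity needed is enantiotopic-group selection without background closure. The substrate secures it by its mirror plane, by holding both acetyls on one face within bonding distance, by offering no other enolisable ketone (C7 and C9 are ketals), and by letting any C4/C11 epimer re-enter through enol or enamine equilibration.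

**Step 12**
Reactants: 18 (4R,5S,10R,11R)-longipin-2-en-1-one 7,9-bis(ethylene ketal)
Product: 19 (4R,5S,10R,11R)-longipin-2-ene-1,7,9-trione
Conditions: 2 M aq. HCl, THF, 40 °C
Reagents that add atoms: water, O
Why: acid-catalysed ketal hydrolysis; no stereocentre can epimerise because C10 is quaternary and C11 is a bridgehead that cannot enolise.

**Step 13**
Reactants: 19 (4R,5S,10R,11R)-longipin-2-ene-1,7,9-trione
Product: 20 (4R,5S,9R,10R,11R)-9-hydroxylongipin-2-ene-1,7-dione
Conditions: (S)-2-methyl-CBS-oxazaborolidine (20 mol%), catecholborane (1.1 equiv), toluene, −78 °C; pH 7 buffer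
Reagents that add atoms: none
Why: CBS reduction in which the C9 carbonyl, flanked by the tied-back cyclobutane carbon C10, should be more accessible than the C7 carbonyl shielded on both faces by the C6 methyls and more electrophilic than the conjugated C1 ketone; the (S)-catalyst, with C10 as the large group, delivers hydride to give the (9R)-alcohol under catalyst control, since the two faces of the bridge are nearly equivalent in the substrate.

**Step 14**
Reactants: 20 (4R,5S,9R,10R,11R)-9-hydroxylongipin-2-ene-1,7-dione; 21 3-methylbutanal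
Product: 22 (4R,5S,7R,9R,10R,11R)-7-hydroxy-9-(3-methylbutanoyloxy)longipin-2-en-1-one
Conditions: 21 (8 equiv), SmI2 (0.3 equiv), THF, −10 °C
Reagents that add atoms: none
Why: Evans–Tishchenko reaction, in which the samarium-bound hemiacetal of the C9 hydroxyl with 21 delivers its hydride intramolecularly to C7 on the face of O9, giving the 1,3-anti (7R) alcohol and leaving the acyl group on O9 as the isovalerate.

**Step 15**
Reactants: 22 (4R,5S,7R,9R,10R,11R)-7-hydroxy-9-(3-methylbutanoyloxy)longipin-2-en-1-one; 23 angelic acid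
Product: 24 (4R,5S,7R,9R,10R,11R)-7-angeloyloxy-9-isovaleroyloxylongipin-2-en-1-one (CNP0240547.2)
Conditions: 23, 2,4,6-trichlorobenzoyl chloride, Et3N, toluene, rt; then 22, 80 °C
Reagents that add atoms: none
Why: Yamaguchi mixed-anhydride esterification of the only free hydroxyl; DMAP-free conditions in toluene should keep the Z-angelate from isomerising to the tiglate.

**Compound list**

1 | 2-methylbut-3-enoic acid (racemic) | C=CC(C)C(O)=O | starting material
2 | methyl bromoacetate | COC(=O)CBr | starting material
3 | rac-2-ethenyl-4-methoxy-2-methyl-4-oxobutanoic acid | C=CC(C)(CC(=O)OC)C(O)=O | intermediate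
4 | 2,2-dimethylbut-3-enoic acid | C=CC(C)(C)C(O)=O | starting material
5 | 3,3-dimethylpent-4-en-2-one | C=CC(C)(C)C(C)=O | intermediate
6 | rac-methyl 3-(chlorocarbonyl)-3-methylpent-4-enoate | C=CC(C)(CC(=O)OC)C(Cl)=O | intermediate (not isolated)
7 | rac-methyl 3-ethenyl-3,7,7-trimethyl-4,6-dioxonon-8-enoate | C=CC(C)(CC(=O)OC)C(=O)CC(=O)C(C)(C)C=C | intermediate
8 | rac-methyl 2-(1,4,4-trimethyl-5,7-dioxocyclohept-2-en-1-yl)acetate | COC(=O)CC1(C)C=CC(C)(C)C(=O)CC1=O | intermediate
9 | rac-methyl 2-[5,5:7,7-bis(ethylenedioxy)-1,4,4-trimethylcyclohept-2-en-1-yl]acetate | COC(=O)CC1(C)C=CC(C)(C)C2(OCCO2)CC13OCCO3 | intermediate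
10 | methyl 4,4,4-trifluoro-3-oxo-2-[5,5:7,7-bis(ethylenedioxy)-1,4,4-trimethylcyclohept-2-en-1-yl]butanoate (stereoisomer mixture) | COC(=O)C(C(=O)C(F)(F)F)C1(C)C=CC(C)(C)C2(OCCO2)CC13OCCO3 | intermediate (not isolated)
11 | rac-methyl 2-diazo-2-[5,5:7,7-bis(ethylenedioxy)-1,4,4-trimethylcyclohept-2-en-1-yl]acetate | COC(=O)C(=[N+]=[N-])C1(C)C=CC(C)(C)C2(OCCO2)CC13OCCO3 | intermediate
12 | rac-methyl 3,3:5,5-bis(ethylenedioxy)-2,6,6-trimethyltricyclo[5.1.0.0(2,8)]octane-1-carboxylate (bicyclobutane, C1–C8 central bond = C4–C11; wings C2 and C7 bridged endo,endo) | CC1(C)C2(OCCO2)CC3(OCCO3)[C@@]4(C)[C@@]5(C(=O)OC)[C@@H]1[C@@H]45 | intermediate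
13 | rac-3,3:5,5-bis(ethylenedioxy)-1-(1-methoxyethenyl)-2,6,6-trimethyltricyclo[5.1.0.0(2,8)]octane | CC1(C)C2(OCCO2)CC3(OCCO3)[C@@]4(C)[C@@]5(C(OC)=C)[C@@H]1[C@@H]45 | intermediate
14 | rac-8-acetyl-3,3:5,5-bis(ethylenedioxy)-1-(1-methoxyethenyl)-2,6,6-trimethyltricyclo[5.1.0.0(2,8)]octane | CC1(C)C2(OCCO2)CC3(OCCO3)[C@@]4(C)[C@@]5(C(OC)=C)[C@@H]1[C@@]45C(C)=O | intermediate (not isolated)
15 | 1,8-diacetyl-3,3:5,5-bis(ethylenedioxy)-2,6,6-trimethyltricyclo[5.1.0.0(2,8)]octane (achiral, mirror plane through C2, C7 and the C3–C6 bridge) | CC1(C)C2(OCCO2)CC3(OCCO3)[C@@]4(C)[C@@]5(C(C)=O)[C@@H]1[C@@]45C(C)=O | intermediate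
16 | meso-7,8-diacetyl-2,2:4,4-bis(ethylenedioxy)-1,5,5-trimethylbicyclo[4.1.1]octane (acetyls cis to each other, anti to the four-carbon bridge) | CC1(C)C2(OCCO2)CC3(OCCO3)[C@@]4(C)[C@H](C(C)=O)[C@@H]1[C@@H]4C(C)=O | intermediate
17 | 3-hydroxylongipinan-1-one 7,9-bis(ethylene ketal), aldol adduct with the core of 18, C3 configuration undefined | CC1(C)C2(OCCO2)CC3(OCCO3)[C@@]4(C)[C@@H]5C(=O)CC(C)(O)[C@H]4[C@@H]51 | intermediate (not isolated)
18 | (4R,5S,10R,11R)-longipin-2-en-1-one 7,9-bis(ethylene ketal) | CC1(C)C2(OCCO2)CC3(OCCO3)[C@@]4(C)[C@@H]5C(=O)C=C(C)[C@H]4[C@@H]51 | intermediate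
19 | (4R,5S,10R,11R)-longipin-2-ene-1,7,9-trione | CC1(C)C(=O)CC(=O)[C@@]2(C)[C@@H]3C(=O)C=C(C)[C@H]2[C@@H]31 | intermediate
20 | (4R,5S,9R,10R,11R)-9-hydroxylongipin-2-ene-1,7-dione | CC1(C)C(=O)C[C@@H](O)[C@@]2(C)[C@@H]3C(=O)C=C(C)[C@H]2[C@@H]31 | intermediate
21 | 3-methylbutanal | CC(C)CC=O | starting material
22 | (4R,5S,7R,9R,10R,11R)-7-hydroxy-9-(3-methylbutanoyloxy)longipin-2-en-1-one | CC1(C)[C@H](O)C[C@@H](OC(=O)CC(C)C)[C@@]2(C)[C@@H]3C(=O)C=C(C)[C@H]2[C@@H]31 | intermediate
23 | angelic acid, (Z)-2-methylbut-2-enoic acid | C/C=C(/C)C(=O)O | starting material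
24 | (4R,5S,7R,9R,10R,11R)-7-angeloyloxy-9-isovaleroyloxylongipin-2-en-1-one | C/C=C(/C)C(=O)O[C@@H]1C[C@@H](OC(=O)CC(C)C)[C@@]2(C)[C@@H]3C(=O)C=C(C)[C@H]2[C@@H]3C1(C)C | target

**Step count and risks**

Total steps: 15. Longest linear sequence: 14 (steps 1 and 3–15 from 1); step 2 is a one-step side branch.

Steps most likely to fail:

1. Step 11 (proposed new method). The closure to the strained bicyclo[3.1.1]heptenone may be too slow under aminocatalysis, or the catalyst may discriminate poorly between the two enantiotopic acetyls. Fallback with known chemistry: setting out from 16, an ordinary base-mediated intramolecular aldol condensation (KOt-Bu, t-BuOH, rt) should give the racemic enone, that is 18 together with its antipode (4S,5R,10S,11S)-longipin-2-en-1-one 7,9-bis(ethylene ketal) F1. Acid hydrolysis as in step 12 should give 19 together with (4S,5R,10S,11S)-longipin-2-ene-1,7,9-trione F2. The (S)-CBS reduction of step 13 then serves as a reagent-controlled divergent reduction: 19 gives 20, and F2 gives the diastereomeric (4S,5R,9R,10S,11S)-9-hydroxylongipin-2-ene-1,7-dione F3, which is removed by chromatography. The route is rejoined at 20.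

2. Step 7. The carbenoid may insert into the OCH2 bonds of the C9 dioxolane or undergo 1,2-vinyl migration instead of adding to the hindered ring alkene. Fallback: setting out from 11, metal-free heating (toluene, 80 °C) should effect an intramolecular 1,3-dipolar cycloaddition of the diazo ester onto the ring alkene. This gives the cyclopropane-fused 1-pyrazoline rac-methyl 2,3-diazabicyclo[3.1.0]hex-2-ene-1-carboxylate spanned by the bis-ketal chain F4. Irradiation at 350 nm should extrude dinitrogen and close the 1,3-diradical to the bicyclobutane. No free carbenoid is involved. The route is rejoined at 12.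

3. Step 13. Site selectivity between the C9 and C7 carbonyls may be lost, or the C1 enone may be reduced as well. Fallback: setting out from 19, exhaustive reduction with the (S)-CBS catalyst and BH3·SMe2 should give (7R,9R)-longipin-2-ene-1,7,9-triol F5, with both bridge carbinols under catalyst control. MnO2 in CH2Cl2 re-oxidises only the allylic C1 alcohol to (7R,9R)-7,9-dihydroxylongipin-2-en-1-one F6. Hindrance-controlled mono-acylation with isovaleric anhydride and pyridine at −20 °C should then esterify the less shielded C9 hydroxyl. The route is rejoined at 22.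

**Further compounds**

F1 | step 11 | (4S,5R,10S,11S)-longipin-2-en-1-one 7,9-bis(ethylene ketal) | CC1(C)C2(OCCO2)CC3(OCCO3)[C@]4(C)[C@H]5C(=O)C=C(C)[C@@H]4[C@H]51
F2 | step 11 | (4S,5R,10S,11S)-longipin-2-ene-1,7,9-trione | CC1(C)C(=O)CC(=O)[C@]2(C)[C@H]3C(=O)C=C(C)[C@@H]2[C@H]31
F3 | step 11 | (4S,5R,9R,10S,11S)-9-hydroxylongipin-2-ene-1,7-dione | CC1(C)C(=O)C[C@@H](O)[C@]2(C)[C@H]3C(=O)C=C(C)[C@@H]2[C@H]31
F4 | step 7 | rac-methyl 2,3-diazabicyclo[3.1.0]hex-2-ene-1-carboxylate spanned C4 to C6 by the 1,1-dimethyl-2,2:4,4-bis(ethylenedioxy)butane-1,4-diyl chain, 6-methyl (cyclopropane-fused 1-pyrazoline) | CC1(C)C2(OCCO2)CC3(OCCO3)[C@@]4(C)[C@@]5(C(=O)OC)N=N[C@@H]1[C@@H]45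
F5 | step 13 | (4R,5S,7R,9R,10R,11R)-longipin-2-ene-1,7,9-triol, C1 configuration undefined | CC1(C)[C@H](O)C[C@@H](O)[C@@]2(C)[C@@H]3C(O)C=C(C)[C@H]2[C@@H]31
F6 | step 13 | (4R,5S,7R,9R,10R,11R)-7,9-dihydroxylongipin-2-en-1-one | CC1(C)[C@H](O)C[C@@H](O)[C@@]2(C)[C@@H]3C(=O)C=C(C)[C@H]2[C@@H]31
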